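## Retrosynthetic overview

1. Target ⇒ alkene hydrogenation and Julia–Kocienski olefination across the middle of the hexamethylene tether: an (S)-phthalide acetaldehyde plus a spiroketal tetrazolyl sulfone.
2. Phthalide acetaldehyde ⇒ the lactone ring is closed by an enantioselective intramolecular oxa-Michael addition of a benzoic acid onto an ortho (E)-α'-hydroxy enone, whose ketol unit is then cut down to CHO. The enone comes from aldol condensation of 2-formyl-4,6-dimethoxybenzoic acid, made from 3,5-dimethoxybenzaldehyde.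
3. Spiroketal sulfone ⇒ acid-mediated double cyclisation of a 2,8-dihydroxy-5-ketone, assembled by two successive alkylations of acetone N,N-dimethylhydrazone with (S)-propylene oxide and an (S)-epichlorohydrin-derived epoxide.
4. Ring order: both tetrahydrofuran rings of the spiroketal form together on one branch, the lactone ring forms on the other branch, and the branches are joined last. The arene is bought.

Assumption: the SMILES is read as 3S in the lactone and 2S,5S,7S in the spiroketal (C2 methyl-bearing, C5 spiro, C7 chain-bearing); acetone N,N-dimethylhydrazone and benzyl 3-bromopropyl ether are taken as catalogue chemicals.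

## Route

**Step 1**
Reactants: 1 3,5-dimethoxybenzaldehyde
Product: 2 2-bromo-3,5-dimethoxybenzaldehyde
Conditions: NBS, MeCN, 0 °C → rt
Reagents that add atoms: N-bromosuccinimide, O=C1CCC(=O)N1Br
Why: Electrophilic aromatic bromination goes to the position ortho to CHO, which is para to one methoxy and ortho to the other and less crowded than the site between the two methoxy groups.

**Step 2**
Reactants: 2 2-bromo-3,5-dimethoxybenzaldehyde
Product: 3 2-(2-bromo-3,5-dimethoxyphenyl)-1,3-dioxolane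
Conditions: HOCH2CH2OH, p-TsOH·H2O (cat.), toluene, reflux, Dean–Stark
Reagents that add atoms: ethylene glycol, OCCO
Why: Acetalisation with azeotropic water removal masks the aldehyde against the organolithium step.

**Step 3**
Reactants: 3 2-(2-bromo-3,5-dimethoxyphenyl)-1,3-dioxolane
Product: 6 3-hydroxy-5,7-dimethoxyisobenzofuran-1(3H)-one (ring tautomer of 2-formyl-4,6-dimethoxybenzoic acid), via aryllithium 4 (not isolated), via lithium dioxolanylbenzoate 5 (not isolated)
Conditions: n-BuLi, THF, −78 °C; CO2 (g), −78 °C → rt; then 2 M HCl, THF/H2O, rt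
Reagents that add atoms: carbon dioxide, O=C=O; water, O
Why: Bromine–lithium exchange and carboxylation place the acid next to the masked aldehyde, and aqueous acid removes the acetal so the formyl acid closes to its lactol.

**Step 4**
Reactants: 6 3-hydroxy-5,7-dimethoxyisobenzofuran-1(3H)-one; 7 3-hydroxy-3-methylbutan-2-one
Product: 8 (E)-2-(4-hydroxy-4-methyl-3-oxopent-1-en-1-yl)-4,6-dimethoxybenzoic acid
Conditions: LiOH·H2O (3 equiv), MeOH/H2O, rt; then 1 M HCl to pH 3 at 0 °C, fast extraction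
Reagents that add atoms: none
Why: Claisen–Schmidt aldol condensation of the ring-opened formyl carboxylate with a ketone that can enolise only at its methyl group gives the (E)-enone by E1cB dehydration, and in base the open carboxylate is the stable form (any cyclised racemate reverts by retro-Michael).

**Step 5**
Reactants: 8 (E)-2-(4-hydroxy-4-methyl-3-oxopent-1-en-1-yl)-4,6-dimethoxybenzoic acid
Product: 9 (S)-3-(3-hydroxy-3-methyl-2-oxobutyl)-5,7-dimethoxyisobenzofuran-1(3H)-one
Conditions: quinine- or quinidine-derived 3,5-bis(trifluoromethyl)phenyl squaramide (10 mol %, pseudoenantiomer chosen for (S)-9), CH2Cl2, −20 °C, 48 h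
Reagents that add atoms: none
Why: In this asymmetric intramolecular oxa-Michael addition (5-exo-trig) the quinuclidine nitrogen deprotonates the acid while the squaramide N–H groups hold the ketol carbonyl, so the carboxylate adds to one face of the enone inside a chiral ion pair and sets C3; the sense is checked by chiral HPLC at aldehyde 11, with both pseudoenantiomers of the catalyst available.

**Step 6**
Reactants: 9 (S)-3-(3-hydroxy-3-methyl-2-oxobutyl)-5,7-dimethoxyisobenzofuran-1(3H)-one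
Product: 10 (3S)-3-(2,3-dihydroxy-3-methylbutyl)-5,7-dimethoxyisobenzofuran-1(3H)-one (both carbinol epimers)
Conditions: NaBH4, CeCl3·7H2O, MeOH, −40 °C
Reagents that add atoms: none
Why: Luche-type reduction takes the ketone to the diol under weakly acidic conditions that leave the hindered lactone alone and suppress retro-Michael opening; the new carbinol centre is lost in the next step.

**Step 7**
Reactants: 10 (3S)-3-(2,3-dihydroxy-3-methylbutyl)-5,7-dimethoxyisobenzofuran-1(3H)-one
Product: 11 (S)-5,7-dimethoxy-3-(2-oxoethyl)isobenzofuran-1(3H)-one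
Conditions: NaIO4, THF/H2O, 0 °C → rt
Reagents that add atoms: none
Why: Periodate glycol cleavage (Malaprade reaction) releases the aldehyde and acetone under neutral conditions that do not disturb C3.

**Step 8**
Reactants: 12 benzyl 3-bromopropyl ether; 13 (S)-epichlorohydrin
Product: 15 (S)-6-(benzyloxy)-1-chlorohexan-2-ol, via Grignard reagent 14 (not isolated)
Conditions: 12, Mg, THF, 40 °C; then 13, CuI (10 mol %), THF, −40 → −20 °C; sat. aq. NH4Cl
Reagents that add atoms: none
Why: Copper-catalysed Grignard opening of the epoxide at its CH2 terminus leaves the stereocentre untouched and gives the chlorohydrin.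

**Step 9**
Reactants: 15 (S)-6-(benzyloxy)-1-chlorohexan-2-ol
Product: 16 (S)-2-(4-(benzyloxy)butyl)oxirane
Conditions: NaOH (powdered), Et2O, rt
Reagents that add atoms: none
Why: Intramolecular Williamson closure displaces chloride at the primary carbon, so the carbinol configuration is retained in the new epoxide.

**Step 10**
Reactants: 17 acetone N,N-dimethylhydrazone; 18 (S)-propylene oxide
Product: 21 (S)-5-(triethylsilyloxy)hexan-2-one N,N-dimethylhydrazone, via lithium azaenolate 19 (not isolated), via lithium alkoxide 20 (not isolated)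
Conditions: n-BuLi, THF, −78 → 0 °C; 18, −78 °C → rt; then Et3SiCl, 0 °C
Reagents that add atoms: chlorotriethylsilane, CC[Si](CC)(CC)Cl
Why: Corey–Enders azaenolate alkylation opens the epoxide by SN2 at CH2, so the secondary carbinol keeps its S configuration, and the alkoxide is capped in the same flask.

**Step 11**
Reactants: 21 (S)-5-(triethylsilyloxy)hexan-2-one N,N-dimethylhydrazone; 16 (S)-2-(4-(benzyloxy)butyl)oxirane
Product: 23 (2S,8S)-12-(benzyloxy)-8-hydroxy-2-(triethylsilyloxy)dodecan-5-one N,N-dimethylhydrazone, via lithium azaenolate 22 (not isolated)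
Conditions: n-BuLi, THF, −78 → 0 °C; 16, 0 °C → rt; H2O
Reagents that add atoms: none
Why: The second azaenolate alkylation occurs at the remaining methyl group (the less substituted α-carbon) and opens the second epoxide at CH2, so both carbinol centres come intact from the chiral pool.

**Step 12**
Reactants: 23 (2S,8S)-12-(benzyloxy)-8-hydroxy-2-(triethylsilyloxy)dodecan-5-one N,N-dimethylhydrazone
Product: 25 (2S,5S,7S)-7-(4-(benzyloxy)butyl)-2-methyl-1,6-dioxaspiro[4.4]nonane, via dihydroxyketone 24 (not isolated)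
Conditions: 2 M HCl, THF, rt; NaHCO3 work-up; preparative HPLC (SiO2); the (5R)-epimer is re-equilibrated (PPTS, CH2Cl2) and recycled
Reagents that add atoms: none
Why: Acid hydrolyses the hydrazone and the silyl ether and the freed dihydroxyketone closes both tetrahydrofuran rings by thermodynamic spiroketalisation; C2 and C7 are fixed by the epoxides, while the spiro carbon forms as a roughly 1:1 pair of epimers (no anomeric bias in a 5,5-system), from which the (5S)-isomer is separated.

**Step 13**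
Reactants: 25 (2S,5S,7S)-7-(4-(benzyloxy)butyl)-2-methyl-1,6-dioxaspiro[4.4]nonane
Product: 26 4-((2S,5S,7S)-7-methyl-1,6-dioxaspiro[4.4]nonan-2-yl)butan-1-ol
Conditions: H2 (1 atm), 10% Pd/C, NaHCO3, EtOAc, rt
Reagents that add atoms: none
Why: Neutral hydrogenolysis removes the benzyl ether without acid, so the spiro centre does not equilibrate.

**Step 14**
Reactants: 26 4-((2S,5S,7S)-7-methyl-1,6-dioxaspiro[4.4]nonan-2-yl)butan-1-ol
Product: 27 5-((4-((2S,5S,7S)-7-methyl-1,6-dioxaspiro[4.4]nonan-2-yl)butyl)thio)-1-phenyl-1H-tetrazole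
Conditions: 1-phenyl-1H-tetrazole-5-thiol, PPh3, DIAD, THF, 0 °C → rt
Reagents that add atoms: 1-phenyl-1H-tetrazole-5-thiol, Sc1nnnn1-c1ccccc1
Why: Mitsunobu thioetherification of the primary alcohol is neutral and leaves the spiroketal untouched.

**Step 15**
Reactants: 27 5-((4-((2S,5S,7S)-7-methyl-1,6-dioxaspiro[4.4]nonan-2-yl)butyl)thio)-1-phenyl-1H-tetrazole
Product: 28 5-((4-((2S,5S,7S)-7-methyl-1,6-dioxaspiro[4.4]nonan-2-yl)butyl)sulfonyl)-1-phenyl-1H-tetrazole
Conditions: mCPBA (2.5 equiv), NaHCO3, CH2Cl2, 0 °C → rt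
Reagents that add atoms: 3-chloroperoxybenzoic acid, O=C(OO)c1cccc(Cl)c1
Why: Buffered peracid oxidation takes the sulfide to the sulfone while the bicarbonate keeps the medium non-acidic for the spiroketal.

**Step 16**
Reactants: 28 5-((4-((2S,5S,7S)-7-methyl-1,6-dioxaspiro[4.4]nonan-2-yl)butyl)sulfonyl)-1-phenyl-1H-tetrazole; 11 (S)-5,7-dimethoxy-3-(2-oxoethyl)isobenzofuran-1(3H)-one
Product: 30 (S)-5,7-dimethoxy-3-(6-((2S,5S,7S)-7-methyl-1,6-dioxaspiro[4.4]nonan-2-yl)hex-2-en-1-yl)isobenzofuran-1(3H)-one (E/Z mixture), via potassium sulfonyl carbanion 29 (not isolated)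
Conditions: KN(SiMe3)2, THF, −78 °C, 30 min; then 11, −78 °C → rt
Reagents that add atoms: none
Why: In this Julia–Kocienski olefination the pre-formed sulfonyl carbanion adds to the aldehyde at −78 °C faster than it enolises it, and Smiles rearrangement with loss of SO2 and tetrazolate gives the alkene, whose geometry does not matter and which leaves all stereocentres untouched.

**Step 17**
Reactants: 30 (S)-5,7-dimethoxy-3-(6-((2S,5S,7S)-7-methyl-1,6-dioxaspiro[4.4]nonan-2-yl)hex-2-en-1-yl)isobenzofuran-1(3H)-one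
Product: 31 (S)-5,7-dimethoxy-3-(6-((2S,5S,7S)-7-methyl-1,6-dioxaspiro[4.4]nonan-2-yl)hexyl)isobenzofuran-1(3H)-one
Conditions: H2 (1 atm), PtO2 (5 mol %), EtOAc, rt
Reagents that add atoms: none
Why: Catalytic hydrogenation saturates the isolated alkene under neutral conditions that spare the lactone C–O bond, the arene and the spiroketal.

## Compound list

1 | 3,5-dimethoxybenzaldehyde | COc1cc(OC)cc(C=O)c1 | starting material
2 | 2-bromo-3,5-dimethoxybenzaldehyde | COc1cc(OC)c(Br)c(C=O)c1 | intermediate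
3 | 2-(2-bromo-3,5-dimethoxyphenyl)-1,3-dioxolane | COc1cc(OC)c(Br)c(C2OCCO2)c1 | intermediate
4 | (2-(1,3-dioxolan-2-yl)-4,6-dimethoxyphenyl)lithium | COc1cc(OC)c([Li])c(C2OCCO2)c1 | intermediate
5 | lithium 2-(1,3-dioxolan-2-yl)-4,6-dimethoxybenzoate | COc1cc(OC)c(C(=O)[O-])c(C2OCCO2)c1.[Li+] | intermediate
6 | 3-hydroxy-5,7-dimethoxyisobenzofuran-1(3H)-one (racemic lactol of 2-formyl-4,6-dimethoxybenzoic acid) | COc1cc(OC)c2c(c1)C(O)OC2=O | intermediate
7 | 3-hydroxy-3-methylbutan-2-one | CC(=O)C(C)(C)O | starting material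
8 | (E)-2-(4-hydroxy-4-methyl-3-oxopent-1-en-1-yl)-4,6-dimethoxybenzoic acid | COc1cc(OC)c(C(=O)O)c(/C=C/C(=O)C(C)(C)O)c1 | intermediate
9 | (S)-3-(3-hydroxy-3-methyl-2-oxobutyl)-5,7-dimethoxyisobenzofuran-1(3H)-one | COc1cc(OC)c2c(c1)[C@H](CC(=O)C(C)(C)O)OC2=O | intermediate
10 | (3S)-3-(2,3-dihydroxy-3-methylbutyl)-5,7-dimethoxyisobenzofuran-1(3H)-one (epimers at the side-chain carbinol) | COc1cc(OC)c2c(c1)[C@H](CC(O)C(C)(C)O)OC2=O | intermediate
11 | (S)-5,7-dimethoxy-3-(2-oxoethyl)isobenzofuran-1(3H)-one | COc1cc(OC)c2c(c1)[C@H](CC=O)OC2=O | intermediate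
12 | benzyl 3-bromopropyl ether | BrCCCOCc1ccccc1 | starting material
13 | (S)-epichlorohydrin | ClC[C@@H]1CO1 | starting material
14 | (3-(benzyloxy)propyl)magnesium bromide | Br[Mg]CCCOCc1ccccc1 | intermediate
15 | (S)-6-(benzyloxy)-1-chlorohexan-2-ol | ClC[C@@H](O)CCCCOCc1ccccc1 | intermediate
16 | (S)-2-(4-(benzyloxy)butyl)oxirane | C1[C@@H](O1)CCCCOCc2ccccc2 | intermediate
17 | acetone N,N-dimethylhydrazone | CC(C)=NN(C)C | starting material
18 | (S)-propylene oxide | C[C@H]1CO1 | starting material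
19 | lithiated acetone N,N-dimethylhydrazone (azaenolate, drawn C-lithiated) | [Li]CC(C)=NN(C)C | intermediate
20 | lithium (S)-5-(2,2-dimethylhydrazinylidene)hexan-2-olate | C[C@H]([O-])CCC(C)=NN(C)C.[Li+] | intermediate
21 | (S)-5-(triethylsilyloxy)hexan-2-one N,N-dimethylhydrazone | C[C@H](O[Si](CC)(CC)CC)CCC(C)=NN(C)C | intermediate
22 | C1-lithiated (S)-5-(triethylsilyloxy)hexan-2-one N,N-dimethylhydrazone (azaenolate) | C[C@H](O[Si](CC)(CC)CC)CCC(C[Li])=NN(C)C | intermediate
23 | (2S,8S)-12-(benzyloxy)-8-hydroxy-2-(triethylsilyloxy)dodecan-5-one N,N-dimethylhydrazone | C[C@H](O[Si](CC)(CC)CC)CCC(=NN(C)C)CC[C@@H](O)CCCCOCc1ccccc1 | intermediate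
24 | (2S,8S)-12-(benzyloxy)-2,8-dihydroxydodecan-5-one | C[C@H](O)CCC(=O)CC[C@@H](O)CCCCOCc1ccccc1 | intermediate
25 | (2S,5S,7S)-7-(4-(benzyloxy)butyl)-2-methyl-1,6-dioxaspiro[4.4]nonane | c1ccccc1COCCCC[C@H]2CC[C@]3(CC[C@H](C)O3)O2 | intermediate
26 | 4-((2S,5S,7S)-7-methyl-1,6-dioxaspiro[4.4]nonan-2-yl)butan-1-ol | OCCCC[C@H]1CC[C@]2(CC[C@H](C)O2)O1 | intermediate
27 | 5-((4-((2S,5S,7S)-7-methyl-1,6-dioxaspiro[4.4]nonan-2-yl)butyl)thio)-1-phenyl-1H-tetrazole | c1ccccc1-n1nnnc1SCCCC[C@H]1CC[C@]2(CC[C@H](C)O2)O1 | intermediate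
28 | 5-((4-((2S,5S,7S)-7-methyl-1,6-dioxaspiro[4.4]nonan-2-yl)butyl)sulfonyl)-1-phenyl-1H-tetrazole | O=S(=O)(CCCC[C@H]1CC[C@]2(CC[C@H](C)O2)O1)c1nnnn1-c1ccccc1 | intermediate
29 | potassium salt of the α-sulfonyl carbanion of 28 | [K+].O=S(=O)([CH-]CCC[C@H]1CC[C@]2(CC[C@H](C)O2)O1)c1nnnn1-c1ccccc1 | intermediate
30 | (S)-5,7-dimethoxy-3-(6-((2S,5S,7S)-7-methyl-1,6-dioxaspiro[4.4]nonan-2-yl)hex-2-en-1-yl)isobenzofuran-1(3H)-one (E/Z mixture) | COc1cc(OC)c2c(c1)[C@H](CC=CCCC[C@H]1CC[C@]3(CC[C@H](C)O3)O1)OC2=O | intermediate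
31 | (S)-5,7-dimethoxy-3-(6-((2S,5S,7S)-7-methyl-1,6-dioxaspiro[4.4]nonan-2-yl)hexyl)isobenzofuran-1(3H)-one | COc1cc(OC)c2c(c1)[C@H](CCCCCC[C@H]1CC[C@]3(CC[C@H](C)O3)O1)OC2=O | target

## Step count and risks

Total step count: 17.
Longest linear sequence: 9 steps (steps 1–7, 16, 17; the branch through steps 8, 9, 11–17 is equally long).

**Step 5 (asymmetric oxa-Michael).** The enantioselectivity and a racemic background cyclisation of acid 8 are both uncertain. The fallback sets the centre by reagent-controlled allylation and closes the lactone by acylation. It sets out from 6: methylation of the ring-opened carboxylate (MeI, K2CO3, DMF) gives methyl 2-formyl-4,6-dimethoxybenzoate F1. Brown allylation with (−)-B-allyldiisopinocampheylborane (Et2O, −78 °C, ethanolamine work-up) is expected, by analogy with benzaldehyde, to give the (S)-carbinol, whose alkoxide lactonises onto the neighbouring ester to give (S)-3-allyl-5,7-dimethoxyisobenzofuran-1(3H)-one F2. Ozonolysis (O3, CH2Cl2/MeOH, −78 °C, then PPh3) cuts the allyl group to the aldehyde, and the route is rejoined at 11. This material also serves as the reference for checking the configuration of 11 from step 5.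

**Step 12 (spiro centre).** The two spiro epimers form in about equal amounts and may not separate at the benzyl ether stage. The fallback moves the resolution to the UV-active end products. It sets out from 23: the acid step is run as before but the 1:1 mixture of 25 and (2S,5R,7S)-7-(4-(benzyloxy)butyl)-2-methyl-1,6-dioxaspiro[4.4]nonane F3 is carried unseparated through steps 13 to 17. Alongside 26, 27, 28 and 30 this gives 4-((2S,5R,7S)-7-methyl-1,6-dioxaspiro[4.4]nonan-2-yl)butan-1-ol F4, 5-((4-((2S,5R,7S)-7-methyl-1,6-dioxaspiro[4.4]nonan-2-yl)butyl)thio)-1-phenyl-1H-tetrazole F5, 5-((4-((2S,5R,7S)-7-methyl-1,6-dioxaspiro[4.4]nonan-2-yl)butyl)sulfonyl)-1-phenyl-1H-tetrazole F6 and (S)-5,7-dimethoxy-3-(6-((2S,5R,7S)-7-methyl-1,6-dioxaspiro[4.4]nonan-2-yl)hex-2-en-1-yl)isobenzofuran-1(3H)-one F7. The final hydrogenation then gives the target together with (S)-5,7-dimethoxy-3-(6-((2S,5R,7S)-7-methyl-1,6-dioxaspiro[4.4]nonan-2-yl)hexyl)isobenzofuran-1(3H)-one F8. The two phthalides are separated by semi-preparative HPLC, F8 is re-equilibrated at the spiro carbon only (PPTS, CH2Cl2) and re-separated, and the route is rejoined at 31.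

**Step 16 (Julia–Kocienski olefination).** The β-acyloxy aldehyde 11 can enolise and ring-open by E1cB elimination, or racemise, under the basic conditions. The fallback reverses the polarity of the coupling so that the base-sensitive aldehyde is never exposed to a carbanion. It sets out from 11 and 26. Reduction of 11 (NaBH4, MeOH, 0 °C) gives (S)-3-(2-hydroxyethyl)-5,7-dimethoxyisobenzofuran-1(3H)-one F9. Mitsunobu reaction with 1-phenyl-1H-tetrazole-5-thiol (PPh3, DIAD, THF) gives (S)-5,7-dimethoxy-3-(2-((1-phenyl-1H-tetrazol-5-yl)thio)ethyl)isobenzofuran-1(3H)-one F10, and oxidation (mCPBA, NaHCO3, CH2Cl2) gives (S)-5,7-dimethoxy-3-(2-((1-phenyl-1H-tetrazol-5-yl)sulfonyl)ethyl)isobenzofuran-1(3H)-one F11. Dess–Martin oxidation of 26 gives 4-((2S,5S,7S)-7-methyl-1,6-dioxaspiro[4.4]nonan-2-yl)butanal F12. Julia–Kocienski coupling of F11 with F12 under Barbier conditions (KN(SiMe3)2 added to both at −78 °C in THF) forms the same double bond, and the route is rejoined at 30.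

## Further compounds

F1 | step 5 | methyl 2-formyl-4,6-dimethoxybenzoate | COC(=O)c1c(C=O)cc(OC)cc1OC
F2 | step 5 | (S)-3-allyl-5,7-dimethoxyisobenzofuran-1(3H)-one | COc1cc(OC)c2c(c1)[C@H](CC=C)OC2=O
F3 | step 12 | (2S,5R,7S)-7-(4-(benzyloxy)butyl)-2-methyl-1,6-dioxaspiro[4.4]nonane | c1ccccc1COCCCC[C@H]2CC[C@@]3(CC[C@H](C)O3)O2
F4 | step 12 | 4-((2S,5R,7S)-7-methyl-1,6-dioxaspiro[4.4]nonan-2-yl)butan-1-ol | OCCCC[C@H]1CC[C@@]2(CC[C@H](C)O2)O1
F5 | step 12 | 5-((4-((2S,5R,7S)-7-methyl-1,6-dioxaspiro[4.4]nonan-2-yl)butyl)thio)-1-phenyl-1H-tetrazole | c1ccccc1-n1nnnc1SCCCC[C@H]1CC[C@@]2(CC[C@H](C)O2)O1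
F6 | step 12 | 5-((4-((2S,5R,7S)-7-methyl-1,6-dioxaspiro[4.4]nonan-2-yl)butyl)sulfonyl)-1-phenyl-1H-tetrazole | O=S(=O)(CCCC[C@H]1CC[C@@]2(CC[C@H](C)O2)O1)c1nnnn1-c1ccccc1
F7 | step 12 | (S)-5,7-dimethoxy-3-(6-((2S,5R,7S)-7-methyl-1,6-dioxaspiro[4.4]nonan-2-yl)hex-2-en-1-yl)isobenzofuran-1(3H)-one | COc1cc(OC)c2c(c1)[C@H](CC=CCCC[C@H]1CC[C@@]3(CC[C@H](C)O3)O1)OC2=O
F8 | step 12 | (S)-5,7-dimethoxy-3-(6-((2S,5R,7S)-7-methyl-1,6-dioxaspiro[4.4]nonan-2-yl)hexyl)isobenzofuran-1(3H)-one | COc1cc(OC)c2c(c1)[C@H](CCCCCC[C@H]1CC[C@@]3(CC[C@H](C)O3)O1)OC2=O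
F9 | step 16 | (S)-3-(2-hydroxyethyl)-5,7-dimethoxyisobenzofuran-1(3H)-one | COc1cc(OC)c2c(c1)[C@H](CCO)OC2=O
F10 | step 16 | (S)-5,7-dimethoxy-3-(2-((1-phenyl-1H-tetrazol-5-yl)thio)ethyl)isobenzofuran-1(3H)-one | COc1cc(OC)c2c(c1)[C@H](CCSc1nnnn1-c1ccccc1)OC2=O
F11 | step 16 | (S)-5,7-dimethoxy-3-(2-((1-phenyl-1H-tetrazol-5-yl)sulfonyl)ethyl)isobenzofuran-1(3H)-one | COc1cc(OC)c2c(c1)[C@H](CCS(=O)(=O)c1nnnn1-c1ccccc1)OC2=O
F12 | step 16 | 4-((2S,5S,7S)-7-methyl-1,6-dioxaspiro[4.4]nonan-2-yl)butanal | O=CCCC[C@H]1CC[C@]2(CC[C@H](C)O2)O1
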